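The runs were generated by integration with made-up constants, and the scatter is random.

The ratio of E in green to E in grey after 50.0 min is 1.62, for a ratio of Z of 1.33, so I read an order in Z of about 1.67. I took it that D and Z make E, with X as the second substrate.

| flask | D | Z | X | temperature | remark | time |
|---|---|---|---|---|---|---|
| green | 0.50 M | 0.60 M | 0.50 M | −10 °C | run made earlier |  |
| violet | 0.50 M | 0.30 M | 0.50 M | 5 °C | run made earlier |  |
| grey | 0.50 M | 0.45 M | 0.50 M | −10 °C | run made earlier |  |
| ochre | 0.50 M | 0.60 M | 1 M | 5 °C | run made earlier |  |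
| eta | 0.50 M | 0.600 M | 0.500 M (fed, over 50 min) | 5 °C | all else is in the flask from the start; the feed brings no volume worth counting | 1.0 h |
| theta | 0.50 M (fed, over 50 min) | 0.600 M | 0.500 M |  | the addition at −25 °C, then warmed to 5 °C; the feed brings no volume worth counting | 1.0 h |
| beta | 0.50 M | 0.600 M | 0.500 M | 5 °C | everything together at the start | 1.0 h |
| delta | 0.50 M (fed, over 50 min) | 0.600 M | 0.500 M | 5 °C | all else is in the flask from the start; the feed brings no volume worth counting | 1.0 h |

| green: time / min | green: E / % | violet: time / min | violet: E / % | grey: time / h | grey: E / % | ochre: time / min | ochre: E / % |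
|---|---|---|---|---|---|---|---|
| 20.0 | 7.0 | 20.0 | 6.9 | 0.333 | 3.2 | 10.0 | 6.4 |
| 40.0 | 9.2 | 40.0 | 10.5 | 0.833 | 6.3 | 25.0 | 11.2 |
| 50.0 | 10.2 | 50.0 | 12.9 | 2.00 | 11.8 | 50.0 | 17.2 |
| 80.0 | 12.6 | 80.0 | 17.1 | 3.00 | 14.3 | 80.0 | 21.8 |

(standard deviation of a reading: 1 percentage point)

1. the flask with the highest amount of E, in percent of the D charged ("all alike" if they lie within 1.5 percentage points) (eta / theta / beta / delta / all alike)
2. final E, as a percentage of the D charged, in eta
3. final E, as a percentage of the D charged, in theta
4. final E, as a percentage of the D charged, in beta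
5. final E, as a percentage of the D charged, in delta



Beta has no twin among the runs, so I bracketed it at 1.0 h. Ochre, read between its points, gave 18.7% with twice the X. Violet, read the same way and scaled to 0.600 M of Z by that order, gave 45.7%. That is more than ochre, so X seemed to hold E down, but the scaling ignored the bending of the curves. I took the geometric mean, 29.2%, and this was my weak link.

I assumed E forms at first order in c_D, since the runs I read never varied D. Under a steady feed (semi-batch dosing), with the D that reacts left out of my reckoning, c_D climbs in a straight line, so it averages half the charge during the feed, and over 1.0 h I reckoned that delta gets 0.583 of what beta gets. I called this the exposure share: the time integral of c_D in a flask, divided by that of a flask with D in from the start. I let it multiply beta's E, taking c_Z as equal in the flasks compared. Theta feeds cold, so I counted its warm time, an exposure share of 0.167, and left out the E formed cold. Eta keeps beta's exposure share and gets its X by feed, and X had seemed to hold E down, so I committed to eta as the most.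

| flask | exposure share | my E |
|---|---|---|
| eta | 1 | above beta |
| beta | 1 | 29.2% |
| delta | 0.583 | 17.1% |
| theta | 0.167 | 4.87% |

The forecast named delta, with 21% for eta, 11% for theta, 22% for beta and 25% for delta, holding that “Feeding D lowers its concentration and trims the second-order loss”.

The flasks gave 31.1% in eta, 8.02% in theta, 27.0% in beta and 16.8% in delta, so eta stood highest.

    D + Z ⇌ E (K = 36.0 L mol⁻¹, k = 4.70 × 10⁻⁴ L mol⁻¹ s⁻¹, Ea = 49.0 kJ mol⁻¹, ΔH = −39.0 kJ mol⁻¹)
    X + Z ⇌ J (K = 3.50 L mol⁻¹, k = 0.00420 L mol⁻¹ s⁻¹, Ea = 50.0 kJ mol⁻¹, ΔH = −46.0 kJ mol⁻¹)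
    Z ⇌ G (K = 0.750, k = 0.00780 s⁻¹, Ea = 85.0 kJ mol⁻¹, ΔH = 5.00 kJ mol⁻¹)
    2 Z → L (k = 5.30 × 10⁻⁵ L mol⁻¹ s⁻¹, Ea = 72.0 kJ mol⁻¹)
    (constants at 5 °C)

With the measured beta in place of my weak link, the exposure share gives delta 15.7% against 16.8%, and theta, adding the E made cold to its warm share, 6.64% against 8.02%. In theta, while the cold feed ran for 50 min, X and Z went to J, which stood at 0.165 M at 0.833 h, with Z at 54.7% of its charge and E at 2.13%. In the warm 10.0 min after it, D with Z made E up to 8.02% while Z fell to 33.5% of its charge.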